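The route rests on cutting the C2–C3 bond of ring B. Both carbons are α to a carboxyl group (C2 sp3; C3 the α-carbon of the C3=C4 acrylate), so they cannot be joined as two enolates; instead C2 is supplied as a redox-active ester and C3 as a vinyl bromide. One nickel-catalysed reductive decarboxylative alkenylation then forms C2–C3, closes ring B and sets C2 cis to the C1 aryl group. Its precursor is an (R)-C1 diarylmethyl malonate bearing one tert-butyl ester and one N-hydroxyphthalimide ester, with a (Z)-α-bromoacrylate ortho on ring A and the (Z)-enol ether already in place; the redox-active ester is made directly before use.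

Key step: step 14

Notation: naphthalene numbering; ring A = benzo ring, ring B = C1–C2–C3–C4–C4a–C8a, ring C = aryl on C1, ring D = aryl of the enol ether. G = 3-methoxy-4-(methoxymethoxy)phenyl. "Enol ether arm" = (Z)-O–C(CO2tBu)=CH–G, with G cis to the ether oxygen. "Bromoacrylate arm" = (Z)-CH=C(Br)CO2tBu, with Br cis to ring A.

Assumption: the target is read as (1R,2R) (C1 aryl and C2 carboxyl cis, (Z)-enol ether); the sense of induction of the two chiral catalysts cannot be predicted with certainty here, so the ligand enantiomer named in step 11 is taken as that giving (R)-C1, and the ligand enantiomer in step 14 is chosen so that the cis product is formed, both antipodes of each ligand being equally available.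

Step 1
Reactants: 1 6-bromoisovanillin (2-bromo-5-hydroxy-4-methoxybenzaldehyde); 2 tert-butyl bromoacetate
Product: 3 tert-butyl (4-bromo-5-formyl-2-methoxyphenoxy)acetate
Conditions: K2CO3, DMF, rt
Reagents that add atoms: none
Why: Williamson ether synthesis; the phenoxide is the only nucleophile formed and displaces bromide from the α-bromo ester, while the aldehyde and aryl bromide are inert to carbonate.

Step 2
Reactants: 3 tert-butyl (4-bromo-5-formyl-2-methoxyphenoxy)acetate
Product: 4 tert-butyl [4-bromo-5-(dimethoxymethyl)-2-methoxyphenoxy]acetate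
Conditions: HC(OMe)3, MeOH, TsOH·H2O (cat.), rt; Et3N quench
Reagents that add atoms: trimethyl orthoformate COC(OC)OC; methanol CO (exchanging methoxy source)
Why: Acid-catalysed acetalisation driven by the orthoformate masks the ring A aldehyde (the future C1 carbon) so that the enolate of step 4 can meet only aldehyde 6; the tert-butyl ester tolerates catalytic acid at room temperature.

Step 3
Reactants: 5 vanillin
Product: 6 3-methoxy-4-(methoxymethoxy)benzaldehyde (G–CHO)
Conditions: MOMCl, iPr2NEt, CH2Cl2, 0 °C to rt
Reagents that add atoms: chloromethyl methyl ether COCCl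
Why: Standard O-alkylation of the phenol (MOM protection) gives an acetal that should survive all later basic and organometallic steps and leave together with the tert-butyl esters.

Step 4
Reactants: 4 tert-butyl [4-bromo-5-(dimethoxymethyl)-2-methoxyphenoxy]acetate; 6 3-methoxy-4-(methoxymethoxy)benzaldehyde
Product: 9 tert-butyl (Z)-2-[4-bromo-5-(dimethoxymethyl)-2-methoxyphenoxy]-3-G-prop-2-enoate, via lithium aldolate 7 (not isolated), via β-acetoxy ester 8 (not isolated)
Conditions: LiN(iPr)2, THF, −78 °C; then 6; then Ac2O, −78 to 0 °C; then DBU, rt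
Reagents that add atoms: none
Why: Lithium ester-enolate aldol addition, acetylation of the aldolate and DBU-induced E1cB elimination give the α-aryloxycinnamate; elimination through the ester-stabilised carbanion should favour the (Z)-alkene with ring D trans to the bulky ester, as is usual for α-aryloxy- and α-alkoxycinnamates.

Step 5
Reactants: 9 tert-butyl (Z)-2-[4-bromo-5-(dimethoxymethyl)-2-methoxyphenoxy]-3-G-prop-2-enoate
Product: 10 tert-butyl (Z)-2-[5-(dimethoxymethyl)-4-formyl-2-methoxyphenoxy]-3-G-prop-2-enoate
Conditions: Pd(OAc)2 (cat.), di(1-adamantyl)-n-butylphosphine, CO/H2 (1:1, 5 bar), TMEDA, toluene, 100 °C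
Reagents that add atoms: carbon monoxide [C-]#[O+]
Why: Palladium-catalysed reductive carbonylation (formylation) of the aryl bromide by oxidative addition, CO insertion and hydrogenolysis of the acyl–palladium species; acetal, esters, MOM ether and the trisubstituted enol ether are inert under these conditions.

Step 6
Reactants: 11 tert-butyl (triphenylphosphoranylidene)acetate
Product: 13 tert-butyl bromo(triphenylphosphoranylidene)acetate, via bromophosphonium bromide 12 (not isolated)
Conditions: Br2, CH2Cl2, 0 °C; then aq. NaOH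
Reagents that add atoms: bromine BrBr
Why: C-bromination of a stabilised ylide followed by deprotonation of the phosphonium salt is the standard preparation of α-bromo ylides.

Step 7
Reactants: 10 tert-butyl (Z)-2-[5-(dimethoxymethyl)-4-formyl-2-methoxyphenoxy]-3-G-prop-2-enoate; 13 tert-butyl bromo(triphenylphosphoranylidene)acetate
Product: 14 tert-butyl (Z)-2-bromo-3-[2-(dimethoxymethyl)-5-methoxy-4-(enol ether arm)phenyl]prop-2-enoate
Conditions: CH2Cl2, rt to 40 °C
Reagents that add atoms: none
Why: Wittig olefination with a stabilised α-bromo ylide places the ester trans to the aryl group, so the (Z)-bromoacrylate with bromine cis to ring A, the geometry needed for ring closure, should predominate.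

Step 8
Reactants: 14 tert-butyl (Z)-2-bromo-3-[2-(dimethoxymethyl)-5-methoxy-4-(enol ether arm)phenyl]prop-2-enoate
Product: 15 tert-butyl (Z)-2-bromo-3-[2-formyl-5-methoxy-4-(enol ether arm)phenyl]prop-2-enoate
Conditions: PPTS (cat.), acetone/H2O, rt
Reagents that add atoms: water O
Why: Acid-catalysed acetal hydrolysis; the dimethyl acetal of an electron-rich benzaldehyde is cleaved under conditions far too mild to affect aryl MOM ethers, tert-butyl esters or the vinyl bromide.

Step 9
Reactants: 15 tert-butyl (Z)-2-bromo-3-[2-formyl-5-methoxy-4-(enol ether arm)phenyl]prop-2-enoate; 16 Meldrum's acid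
Product: 17 5-{[2-(bromoacrylate arm)-4-methoxy-5-(enol ether arm)phenyl]methylidene}-2,2-dimethyl-1,3-dioxane-4,6-dione
Conditions: piperidine (cat.), AcOH (cat.), toluene, 4 Å MS, rt
Reagents that add atoms: none
Why: Knoevenagel condensation of an aromatic aldehyde with Meldrum's acid (pKa about 5); the acceptor is symmetrical, so no alkene geometry arises.

Step 10
Reactants: 18 2-methoxy-4-(4,4,5,5-tetramethyl-1,3,2-dioxaborolan-2-yl)phenol
Product: 19 2-G-4,4,5,5-tetramethyl-1,3,2-dioxaborolane
Conditions: MOMCl, iPr2NEt, CH2Cl2, 0 °C to rt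
Reagents that add atoms: chloromethyl methyl ether COCCl
Why: MOM protection by O-alkylation of the phenol; the pinacol boronate is unaffected by the weakly basic conditions.

Step 11
Reactants: 17 arylidene Meldrum's acid; 19 2-G-4,4,5,5-tetramethyl-1,3,2-dioxaborolane
Product: 20 5-{(R)-[2-(bromoacrylate arm)-4-methoxy-5-(enol ether arm)phenyl](G)methyl}-2,2-dimethyl-1,3-dioxane-4,6-dione
Conditions: [RhCl(C2H4)2]2 (cat.), (R,R)-2,5-diphenylbicyclo[2.2.2]octa-2,5-diene, aq. KOH (substoichiometric), 1,4-dioxane, 50 °C
Reagents that add atoms: none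
Why: Hayashi–Miyaura rhodium-catalysed asymmetric 1,4-addition; the aryl–rhodium species adds to the strongly electrophilic alkylidene Meldrum's acid far faster than to the trisubstituted acrylates or the vinyl bromide, and the chiral diene on rhodium selects the enantiotopic face of the arylidene so that C1 is set as (R).

Step 12
Reactants: 20 (R)-Meldrum's acid adduct
Product: 21 (3R)-2-(tert-butoxycarbonyl)-3-[2-(bromoacrylate arm)-4-methoxy-5-(enol ether arm)phenyl]-3-G-propanoic acid (both C2 epimers)
Conditions: tBuOH/toluene (1:1), 85 °C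
Reagents that add atoms: tert-butanol CC(C)(C)O
Why: Thermal alcoholysis of a 5-monosubstituted Meldrum's acid (loss of acetone, trapping of the carboxyketene by tert-butanol) gives the malonic acid mono-tert-butyl ester below its decarboxylation temperature; C1 is untouched and the C2 mixture is irrelevant to the key step.

Step 13
Reactants: 21 malonic half-acid
Product: 22 1-tert-butyl 3-(1,3-dioxoisoindolin-2-yl) 2-{(R)-[2-(bromoacrylate arm)-4-methoxy-5-(enol ether arm)phenyl](G)methyl}propanedioate (both C2 epimers)
Conditions: N-hydroxyphthalimide, iPrN=C=NiPr, CH2Cl2, 0 °C to rt; used at once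
Reagents that add atoms: N-hydroxyphthalimide O=C1c2ccccc2C(=O)N1O
Why: Carbodiimide (Steglich-type) esterification with N-hydroxyphthalimide; no amine base is added so that the acidic malonate-type ester is not eliminated to a ketene, and nothing but the key step follows.

Step 14
Reactants: 22 redox-active malonate half-ester
Product: 23 di-tert-butyl (1R,2R)-1-G-6-methoxy-7-(enol ether arm)-1,2-dihydronaphthalene-2,3-dicarboxylate
Conditions: NiBr2·diglyme (20 mol %), 2,2'-(cyclopropane-1,1-diyl)bis[cis-3a,8a-dihydro-8H-indeno[1,2-d]oxazole] (24 mol %, its enantiomer chosen for the (1R,2R)-product), Zn dust, NaI, DMA, 0.01 M, 0 °C to rt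
Reagents that add atoms: none
Why: Proposed new method: zerovalent nickel should insert into the vinyl C–Br bond with retention of the (Z)-geometry, single-electron reduction of the N-acyloxyphthalimide should release CO2 and phthalimide to give the planar, ester-stabilised C2 radical, and capture of that radical by the tethered vinylnickel followed by reductive elimination from trivalent nickel forms C2–C3. The closest known reaction type is the intermolecular nickel-catalysed reductive decarboxylative alkenylation of N-hydroxyphthalimide esters with alkenyl bromides, including bis(oxazoline)-controlled enantioselective versions; an intramolecular closure of a malonate-derived radical onto an α-bromoacrylate has no direct precedent. Ring B closes as a six-membered ring by reductive elimination from a seven-membered nickelacycle (the C3=C4 bond ends up inside the ring), which is geometrically possible only because bromine is cis to ring A. The new C2 centre is controlled by the chiral ligand on nickel acting together with the fixed (R)-C1 centre, and because both C2 epimers of 22 give the same radical the step is stereoconvergent. The selectivities needed are cis over trans and nickel capture over 5-exo attack on C4 or simple reduction of the radical; they are to be secured by the matched ligand, by high dilution and by the polarity mismatch between the electrophilic radical and the electron-poor alkene, and direct radical attack at C3 with loss of a bromine atom would lead to the same product.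

Step 15
Reactants: 23 tri-tert-butyl ester bis-MOM ether
Product: 24 (1R,2R)-7-{[(Z)-1-carboxy-2-(4-hydroxy-3-methoxyphenyl)ethenyl]oxy}-1-(4-hydroxy-3-methoxyphenyl)-6-methoxy-1,2-dihydronaphthalene-2,3-dicarboxylic acid (CNP0328417.1)
Conditions: TFA/CH2Cl2 (1:1), H2O (few equiv), 0 °C to rt
Reagents that add atoms: none
Why: Acidolysis; trifluoroacetic acid ionises the three tert-butyl esters (E1, loss of 2-methylpropene) and hydrolyses both MOM acetals in one operation, and since no base is present the epimerisable C2–H and the cis relationship should stay intact.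

Compound list
1 | 6-bromoisovanillin | COc1cc(Br)c(C=O)cc1O | starting material
2 | tert-butyl bromoacetate | CC(C)(C)OC(=O)CBr | starting material
3 | tert-butyl (4-bromo-5-formyl-2-methoxyphenoxy)acetate | COc1cc(Br)c(C=O)cc1OCC(=O)OC(C)(C)C | intermediate
4 | tert-butyl [4-bromo-5-(dimethoxymethyl)-2-methoxyphenoxy]acetate | COc1cc(Br)c(C(OC)OC)cc1OCC(=O)OC(C)(C)C | intermediate
5 | vanillin | COc1cc(C=O)ccc1O | starting material
6 | 3-methoxy-4-(methoxymethoxy)benzaldehyde | COCOc1ccc(C=O)cc1OC | intermediate
7 | lithium aldolate of 4 and 6 (diastereomer mixture, not isolated) | [Li+].COCOc1ccc(C([O-])C(Oc2cc(C(OC)OC)c(Br)cc2OC)C(=O)OC(C)(C)C)cc1OC | intermediate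
8 | tert-butyl 3-acetoxy-2-[4-bromo-5-(dimethoxymethyl)-2-methoxyphenoxy]-3-G-propanoate (diastereomer mixture, not isolated) | COCOc1ccc(C(OC(C)=O)C(Oc2cc(C(OC)OC)c(Br)cc2OC)C(=O)OC(C)(C)C)cc1OC | intermediate
9 | tert-butyl (Z)-2-[4-bromo-5-(dimethoxymethyl)-2-methoxyphenoxy]-3-G-prop-2-enoate | COCOc1ccc(/C=C(\Oc2cc(C(OC)OC)c(Br)cc2OC)C(=O)OC(C)(C)C)cc1OC | intermediate
10 | tert-butyl (Z)-2-[5-(dimethoxymethyl)-4-formyl-2-methoxyphenoxy]-3-G-prop-2-enoate | COCOc1ccc(/C=C(\Oc2cc(C(OC)OC)c(C=O)cc2OC)C(=O)OC(C)(C)C)cc1OC | intermediate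
11 | tert-butyl (triphenylphosphoranylidene)acetate | CC(C)(C)OC(=O)C=P(c1ccccc1)(c1ccccc1)c1ccccc1 | starting material
12 | (1-bromo-2-tert-butoxy-2-oxoethyl)triphenylphosphonium bromide (not isolated) | CC(C)(C)OC(=O)C(Br)[P+](c1ccccc1)(c1ccccc1)c1ccccc1.[Br-] | intermediate
13 | tert-butyl bromo(triphenylphosphoranylidene)acetate | CC(C)(C)OC(=O)C(Br)=P(c1ccccc1)(c1ccccc1)c1ccccc1 | intermediate
14 | tert-butyl (Z)-2-bromo-3-[2-(dimethoxymethyl)-5-methoxy-4-(enol ether arm)phenyl]prop-2-enoate | COCOc1ccc(/C=C(\Oc2cc(C(OC)OC)c(/C=C(\Br)C(=O)OC(C)(C)C)cc2OC)C(=O)OC(C)(C)C)cc1OC | intermediate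
15 | tert-butyl (Z)-2-bromo-3-[2-formyl-5-methoxy-4-(enol ether arm)phenyl]prop-2-enoate | COCOc1ccc(/C=C(\Oc2cc(C=O)c(/C=C(\Br)C(=O)OC(C)(C)C)cc2OC)C(=O)OC(C)(C)C)cc1OC | intermediate
16 | Meldrum's acid | CC1(C)OC(=O)CC(=O)O1 | starting material
17 | arylidene Meldrum's acid | COCOc1ccc(/C=C(\Oc2cc(C=C3C(=O)OC(C)(C)OC3=O)c(/C=C(\Br)C(=O)OC(C)(C)C)cc2OC)C(=O)OC(C)(C)C)cc1OC | intermediate
18 | 2-methoxy-4-(4,4,5,5-tetramethyl-1,3,2-dioxaborolan-2-yl)phenol | COc1cc(B2OC(C)(C)C(C)(C)O2)ccc1O | starting material
19 | 2-[3-methoxy-4-(methoxymethoxy)phenyl]-4,4,5,5-tetramethyl-1,3,2-dioxaborolane | COCOc1ccc(B2OC(C)(C)C(C)(C)O2)cc1OC | intermediate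
20 | (R)-diarylmethyl Meldrum's acid adduct | COCOc1ccc(/C=C(\Oc2cc([C@@H](c3ccc(OCOC)c(OC)c3)C3C(=O)OC(C)(C)OC3=O)c(/C=C(\Br)C(=O)OC(C)(C)C)cc2OC)C(=O)OC(C)(C)C)cc1OC | intermediate
21 | (3R)-malonic acid mono-tert-butyl ester, both C2 epimers | COCOc1ccc(/C=C(\Oc2cc([C@@H](c3ccc(OCOC)c(OC)c3)C(C(=O)O)C(=O)OC(C)(C)C)c(/C=C(\Br)C(=O)OC(C)(C)C)cc2OC)C(=O)OC(C)(C)C)cc1OC | intermediate
22 | N-hydroxyphthalimide ester of 21, (R) at C1, both C2 epimers (key-step precursor) | COCOc1ccc(/C=C(\Oc2cc([C@@H](c3ccc(OCOC)c(OC)c3)C(C(=O)OC(C)(C)C)C(=O)ON3C(=O)c4ccccc4C3=O)c(/C=C(\Br)C(=O)OC(C)(C)C)cc2OC)C(=O)OC(C)(C)C)cc1OC | intermediate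
23 | (1R,2R)-tri-tert-butyl ester bis-MOM ether (key-step product) | COCOc1ccc(/C=C(\Oc2cc3c(cc2OC)C=C(C(=O)OC(C)(C)C)[C@H](C(=O)OC(C)(C)C)[C@@H]3c2ccc(OCOC)c(OC)c2)C(=O)OC(C)(C)C)cc1OC | intermediate
24 | CNP0328417.1, (1R,2R), (Z)-enol ether | COc1cc(/C=C(\Oc2cc3c(cc2OC)C=C(C(=O)O)[C@H](C(=O)O)[C@@H]3c2ccc(O)c(OC)c2)C(=O)O)ccc1O | target

Total step count: 15. Longest linear sequence: 12 (steps 1, 2, 4, 5, 7, 8, 9, 11, 12, 13, 14, 15).

Steps most likely to fail

1. Step 14 (key step).
   - What may go wrong: the C2 radical may be reduced and protonated before nickel captures it, so the carboxyl is lost without ring closure. It may also attack C4 in a 5-exo mode, or be captured on the face that gives the trans arrangement when ligand and C1 are mismatched.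
   - Fallback (known two-electron chemistry, from 21 back to 23): O-allylation of the carboxylate of 21 (allyl bromide, KHCO3, DMF) would give the allyl tert-butyl malonate F1. A Hurtley-type intramolecular C-vinylation of the malonate with the vinyl bromide (CuI, L-proline, Cs2CO3, dioxane, 70 °C) would close ring B to the C2-quaternary diester F2. Pd(PPh3)4/morpholine would remove the allyl group to give the quaternary malonic half-acid F3. Thermal decarboxylation of F3 (toluene, 90 °C) passes through an ester enol that should be protonated on the face remote from ring C, which places the ester cis to ring C and rejoins the route at 23.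

2. Step 11.
   - What may go wrong: insertion may be slow and facial discrimination poor at the ortho-substituted arylidene, protodeboronation of the electron-rich boronate may outpace addition, or aqueous base may hydrolyse the arylidene.
   - Fallback (racemic addition then resolution, from 17 back to 20): commercial 4-bromo-2-methoxyphenol is converted with MOMCl/iPr2NEt into 4-bromo-2-methoxy-1-(methoxymethoxy)benzene F4, and with Mg in THF into [3-methoxy-4-(methoxymethoxy)phenyl]magnesium bromide F5. Uncatalysed conjugate addition of F5 to 17 at −78 °C should give the racemic Meldrum's acid adduct F6. The (R)-enantiomer is then separated by preparative chromatography on a chiral stationary phase, which returns to 20.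

3. Step 15.
   - What may go wrong: the two freed guaiacol rings may be alkylated by tert-butyl or methoxymethyl cations or by formaldehyde, and the acid may isomerise the enol ether.
   - Fallback (staged unmasking, from 23 to 24): ZnBr2/1-propanethiol (CH2Cl2, 0 °C) would first remove both MOM groups, the methoxymethyl unit leaving as a thioether so that no formaldehyde forms, giving the bis-phenol tri-tert-butyl ester F7. The esters are then cleaved separately with 85% aqueous H3PO4 in toluene, which releases only 2-methylpropene and arrives at 24.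

Further compounds
F1 | step 14 | allyl tert-butyl malonate from 21, (R) at C1, both C2 epimers | COCOc1ccc(/C=C(\Oc2cc([C@@H](c3ccc(OCOC)c(OC)c3)C(C(=O)OCC=C)C(=O)OC(C)(C)C)c(/C=C(\Br)C(=O)OC(C)(C)C)cc2OC)C(=O)OC(C)(C)C)cc1OC
F2 | step 14 | (1R)-2-allyl 2,3-di-tert-butyl 1-G-6-methoxy-7-(enol ether arm)-1,2-dihydronaphthalene-2,2,3-tricarboxylate, both C2 epimers | COCOc1ccc(/C=C(\Oc2cc3c(cc2OC)C=C(C(=O)OC(C)(C)C)C(C(=O)OCC=C)(C(=O)OC(C)(C)C)[C@@H]3c2ccc(OCOC)c(OC)c2)C(=O)OC(C)(C)C)cc1OC
F3 | step 14 | (1R)-2,3-bis(tert-butoxycarbonyl)-1-G-6-methoxy-7-(enol ether arm)-1,2-dihydronaphthalene-2-carboxylic acid, both C2 epimers | COCOc1ccc(/C=C(\Oc2cc3c(cc2OC)C=C(C(=O)OC(C)(C)C)C(C(=O)O)(C(=O)OC(C)(C)C)[C@@H]3c2ccc(OCOC)c(OC)c2)C(=O)OC(C)(C)C)cc1OC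
F4 | step 11 | 4-bromo-2-methoxy-1-(methoxymethoxy)benzene | COCOc1ccc(Br)cc1OC
F5 | step 11 | [3-methoxy-4-(methoxymethoxy)phenyl]magnesium bromide | COCOc1ccc([Mg]Br)cc1OC
F6 | step 11 | racemic diarylmethyl Meldrum's acid adduct (racemate of 20) | COCOc1ccc(/C=C(\Oc2cc(C(c3ccc(OCOC)c(OC)c3)C3C(=O)OC(C)(C)OC3=O)c(/C=C(\Br)C(=O)OC(C)(C)C)cc2OC)C(=O)OC(C)(C)C)cc1OC
F7 | step 15 | (1R,2R)-bis-phenol tri-tert-butyl ester | COc1cc(/C=C(\Oc2cc3c(cc2OC)C=C(C(=O)OC(C)(C)C)[C@H](C(=O)OC(C)(C)C)[C@@H]3c2ccc(O)c(OC)c2)C(=O)OC(C)(C)C)ccc1O
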